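The easy step comes first: substrate leaves by two first-order steps side by side, one to intermediate A and one to target.

    substrate → intermediate A (k1 = 0.0945 s⁻¹)
    substrate → target (k2 = 0.127 s⁻¹)
    intermediate A ⇌ intermediate B (K3 = 0.528, k3 = 0.0505 s⁻¹)
    intermediate A ⇌ intermediate C (K4 = 24.8, k4 = 0.00334 s⁻¹)
    intermediate B ⇌ intermediate D (K5 = 0.156, k5 = 0.968 s⁻¹)
    intermediate B ⇌ intermediate E (K6 = 9.3, k6 = 0.0248 s⁻¹)

| flask | substrate | remark | time |
|---|---|---|---|
| theta | 0.50 M | a single well-mixed tank run continuously and read at steady state, 2.5 min in it on average |  |
| delta | 0.50 M | plug flow through a tube for 2.5 min, no back-mixing | 2.5 min |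
| gamma | 0.50 M | everything together in a closed stirred flask, run for 2.5 min | 2.5 min |

- the set-up with the highest amount of target at the outlet or at the end, in percent of the substrate put in ("none" if the first two lie within 2 percentage points) (theta / delta / gamma / none)
- amount of target at the outlet or at the end, in percent of the substrate put in, theta
- amount of target at the outlet or at the end, in percent of the substrate put in, delta
- amount of target at the outlet or at the end, in percent of the substrate put in, gamma

I count in powers of ten. The number of powers of ten by which [substrate] falls in a run I call the decades of decay, with 14.4 for 2.5 min. The share of consumed substrate that becomes target is the selectivity, 57.3 %, and target has no step out, so target is that share of what was consumed.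

Time is the first setting. Delta and gamma give each portion the same age, and half the time still gives 7.20 decades, so by hand target stays put.

The charge is the second. Both rates scale with [substrate], so it cancels from the decades and the selectivity, and by hand target, in percent of the substrate put in, does not move.

The vessel is the third. Theta holds its contents at the outlet [substrate], and the balance leaves a fraction 2.92 %, which is 1.53 decades.

| Set-up | Decades | Target by hand |
|---|---|---|
| theta | 1.53 | 55.7 % |
| delta | 14.4 | 57.3 % |
| gamma | 14.4 | 57.3 % |

The gap of 1.7 percentage points is smaller than the margin of 2 points, so I call it none.

The forecast says none, with 55.7 %, 57.3 % and 57.3 %, holding that “the downstream intermediate equilibria do not matter”.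

The runs give 55.7 % in theta, 57.3 % in delta and 57.3 % in gamma, so the call is none. In delta, target stays within 5 points from 0.31 min to 20 min at least, and from 0.062 M to 4.0 M of substrate at least. The half-lives of substrate by each step alone, 0.12 min to intermediate A and 0.091 min to target, are both far shorter than the 2.5 min of the run. Delta, reckoned at 14.4 decades, reads 0 % substrate at the outlet, while theta, reckoned at 1.53 decades, reads 2.92 %.

Delta read at 4.0 min counts 23.1 decades, so I expect target at the selectivity, 57.3 %. The run reads 57.3 % target and 0 % substrate.

The constants used here were drawn at random within sensible limits; the flask was simulated.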